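Atoms carry prostanoid numbers (C1 = ester carbon). The cyclopentenone ring C8–C12 is never closed as a five-membered ring: its bromoenone C9(=O)–C10(Br)=C11 is read as a collapsed 2-bromoallyl cation, so C10 and its bromine are inserted last. Dibromocarbene adds to the C9=C11 enol double bond of a cyclobutanone silyl enol ether and the strained bicyclo[2.1.0]pentane opens; one operation enlarges the ring, places the bromine and unveils the enone. The precursor is a prochiral 3-alkyl-3-silyloxycyclobutanone whose enantiotopic CH2 arms (C8, C11) are told apart by a chiral lithium amide, which alone sets C12. Aldol condensation at C8 with a C1–C7 enal and desilylation finish the target.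

Key step: step 6

Assumption: precedent does not show which antipode of the C2-symmetric lithium amide removes the pro-C11 proton of the prochiral cyclobutanone; the (R,R)-amide is written, and the (S,S)-amide is used instead if the first run shows the opposite sense.

Step 1
Reactants: 1 (2Z)-oct-2-en-1-ol
Product: 2 (2Z)-1-chlorooct-2-ene
Conditions: NCS, Me2S, CH2Cl2, −20 °C to 0 °C
Reagents that add atoms: N-chlorosuccinimide, O=C1CCC(=O)N1Cl
Why: Corey–Kim chlorination replaces the activated primary allylic hydroxyl by chloride in an SN2 manner under neutral conditions, so neither allylic transposition nor loss of the Z geometry is expected.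

Step 2
Reactants: 2 (2Z)-1-chlorooct-2-ene; 3 3,3-dimethoxycyclobutan-1-one
Product: 5 3,3-dimethoxy-1-[(2Z)-oct-2-en-1-yl]cyclobutan-1-ol, via (2Z)-oct-2-enylbarium chloride 4 (not isolated)
Conditions: BaI2, lithium biphenylide, THF, rt; then 2, −78 °C; then 3, −78 °C
Reagents that add atoms: none
Why: Allylbarium addition: allylic barium reagents formed and kept at −78 °C retain their double-bond geometry and add to ketones through the α-carbon, which should deliver the linear Z-octenyl carbinol on the strain-activated cyclobutanone carbonyl; no stereocentre arises because the ring is symmetric.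

Step 3
Reactants: 5 3,3-dimethoxy-1-[(2Z)-oct-2-en-1-yl]cyclobutan-1-ol
Product: 6 {3,3-dimethoxy-1-[(2Z)-oct-2-en-1-yl]cyclobutoxy}triethylsilane
Conditions: Et3SiOTf, 2,6-lutidine, CH2Cl2, −78 °C
Reagents that add atoms: triethylsilyl trifluoromethanesulfonate, CC[Si](CC)(CC)OS(=O)(=O)C(F)(F)F
Why: Silyl triflate with a hindered pyridine base is the standard silylation of a tertiary alcohol, and at −78 °C the dimethyl ketal should not be activated; the ether blocks later retro-aldol opening of the β-hydroxy cyclobutanone.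

Step 4
Reactants: 6 {3,3-dimethoxy-1-[(2Z)-oct-2-en-1-yl]cyclobutoxy}triethylsilane
Product: 7 3-[(2Z)-oct-2-en-1-yl]-3-(triethylsilyloxy)cyclobutan-1-one
Conditions: PPTS (cat.), acetone/H2O, rt
Reagents that add atoms: water, O
Why: Mild acid-catalysed ketal hydrolysis should leave the tertiary triethylsilyl ether intact and gives an achiral ketone whose two CH2 groups are enantiotopic.

Step 5
Reactants: 7 3-[(2Z)-oct-2-en-1-yl]-3-(triethylsilyloxy)cyclobutan-1-one
Product: 9 (3S)-3-[(2Z)-oct-2-en-1-yl]-1,3-bis(triethylsilyloxy)cyclobut-1-ene, via lithium enolate 8 (not isolated)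
Conditions: lithium bis[(1R)-1-phenylethyl]amide (amine + n-BuLi), Et3SiCl in situ, THF, −100 °C
Reagents that add atoms: chlorotriethylsilane, CC[Si](Cl)(CC)CC
Why: Enantioselective deprotonation of a prochiral cyclobutanone by a C2-symmetric chiral lithium amide with internal silyl chloride quench, a reaction type shown for 3-substituted cyclobutanones: the amide takes a proton from one of the two enantiotopic CH2 groups, that arm becomes the vinylic carbon C11, and this choice alone fixes C12 as (S) in 9, while the in situ trap forestalls enolate equilibration and β-elimination of the silyloxy group.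

Step 6
Reactants: 9 (3S)-3-[(2Z)-oct-2-en-1-yl]-1,3-bis(triethylsilyloxy)cyclobut-1-ene
Product: 12 (4S)-2-bromo-4-[(2Z)-oct-2-en-1-yl]-4-(triethylsilyloxy)cyclopent-2-en-1-one, via dibromobicyclopentane adduct 10 (not isolated), via silyloxyallyl cation bromide 11 (not isolated)
Conditions: CHBr3, KOtBu, hexane, −30 °C to rt
Reagents that add atoms: bromoform, BrC(Br)Br
Why: α-Elimination of HBr from bromoform gives dibromocarbene, which adds as an electrophile to the electron-rich C9=C11 enol double bond of 9 to give the 5,5-dibromo-1-silyloxybicyclo[2.1.0]pentane 10; the strained central C9–C11 bond then opens in a disrotatory two-electron cyclopropyl-to-allyl ionisation with loss of the endo bromide to the silyloxy-stabilised 2-bromoallyl cation 11, and bromide removes the silyl group to leave the C9 ketone conjugated to C10(Br)=C11. The closest known reaction type is the dihalocarbene ring enlargement of cyclic silyl enol ethers to 2-halocycloalk-2-enones. The only ring closed is the cyclopropane, by concerted [2+1] cheletropic addition, and the five-membered ring arises by cleavage of the bond shared by the two small rings, not by a new closure. No lasting stereocentre is made: both bridgehead centres of 10 become sp2, both faces of addition converge, and C12 is untouched and keeps the configuration set in step 5. The step needs chemoselectivity for the enol ether over the C14=C15 alkene, which the much higher nucleophilicity of the silyloxy alkene toward the electrophilic carbene and the use of one equivalent should secure; regiochemistry is fixed because the carbene carbon can only end between C9 and C11.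

Step 7
Reactants: 13 methyl hex-5-enoate; 14 (2E)-but-2-enal
Product: 15 methyl (5E)-7-oxohept-5-enoate
Conditions: second-generation Hoveyda–Grubbs catalyst (cat.), CH2Cl2, 40 °C
Reagents that add atoms: none
Why: Olefin cross-metathesis of a terminal alkene with an excess of an electron-poor enal partner is E-selective and should give the (E)-enal with loss of propene.

Step 8
Reactants: 12 (4S)-2-bromo-4-[(2Z)-oct-2-en-1-yl]-4-(triethylsilyloxy)cyclopent-2-en-1-one; 15 methyl (5E)-7-oxohept-5-enoate
Product: 17 methyl (5E)-7-{(2S)-4-bromo-2-[(2Z)-oct-2-en-1-yl]-5-oxo-2-(triethylsilyloxy)cyclopent-3-en-1-yl}-7-hydroxyhept-5-enoate, via lithium dienolate 16 (not isolated)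
Conditions: LiN(iPr)2, THF, −78 °C; then 15, −78 °C; NH4Cl (aq)
Reagents that add atoms: none
Why: Directed aldol addition: kinetic deprotonation of 12 can only occur at C8 (C12 is quaternary, C11 vinylic), the lithium enolate adds 1,2 to the enal at −78 °C, and loss of the C12 silyloxy group is blocked because it would create a cyclopentadienone; the new centres at C7 and C8 are uncontrolled and vanish in step 9.

Step 9
Reactants: 17 methyl (5E)-7-{(2S)-4-bromo-2-[(2Z)-oct-2-en-1-yl]-5-oxo-2-(triethylsilyloxy)cyclopent-3-en-1-yl}-7-hydroxyhept-5-enoate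
Product: 19 methyl (5E,7E)-7-{(2R)-4-bromo-2-[(2Z)-oct-2-en-1-yl]-5-oxo-2-(triethylsilyloxy)cyclopent-3-en-1-ylidene}hept-5-enoate, via C7 mesylate 18 (not isolated)
Conditions: MsCl, Et3N, CH2Cl2, −20 °C to rt
Reagents that add atoms: none
Why: Mesylation followed by E1cB elimination through the C9 enolate gives the cross-conjugated C7=C8 alkene, and the 7E isomer, in which the C6 alkenyl group turns away from the C9 carbonyl oxygen, is expected to predominate as is usual for this aldol–dehydration on 4,4-disubstituted cyclopentenones; the C12 descriptor changes from S to R only because C8 gains priority.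

Step 10
Reactants: 19 methyl (5E,7E)-7-{(2R)-4-bromo-2-[(2Z)-oct-2-en-1-yl]-5-oxo-2-(triethylsilyloxy)cyclopent-3-en-1-ylidene}hept-5-enoate
Product: 20 methyl (5E,7E)-7-{(2R)-4-bromo-2-hydroxy-2-[(2Z)-oct-2-en-1-yl]-5-oxocyclopent-3-en-1-ylidene}hept-5-enoate
Conditions: HF·pyridine, pyridine, THF, 0 °C
Reagents that add atoms: none
Why: Buffered fluoride cleavage of the tertiary silyl ether should leave the methyl ester, the vinyl bromide and the cross-conjugated dienone untouched, and the C12 alcohol cannot ionise easily because the cation would be cyclopentadienone-like.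

Compound list

1 | (2Z)-oct-2-en-1-ol | CCCCC/C=C\CO | starting material
2 | (2Z)-1-chlorooct-2-ene | CCCCC/C=C\CCl | intermediate
3 | 3,3-dimethoxycyclobutan-1-one | COC1(OC)CC(=O)C1 | starting material
4 | [(2Z)-oct-2-en-1-yl]barium chloride | CCCCC/C=C\C[Ba]Cl | intermediate
5 | 3,3-dimethoxy-1-[(2Z)-oct-2-en-1-yl]cyclobutan-1-ol | CCCCC/C=C\CC1(O)CC(OC)(OC)C1 | intermediate
6 | {3,3-dimethoxy-1-[(2Z)-oct-2-en-1-yl]cyclobutoxy}triethylsilane | CCCCC/C=C\CC1(O[Si](CC)(CC)CC)CC(OC)(OC)C1 | intermediate
7 | 3-[(2Z)-oct-2-en-1-yl]-3-(triethylsilyloxy)cyclobutan-1-one (achiral, prochiral at C3) | CCCCC/C=C\CC1(O[Si](CC)(CC)CC)CC(=O)C1 | intermediate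
8 | lithium (3S)-3-[(2Z)-oct-2-en-1-yl]-3-(triethylsilyloxy)cyclobut-1-en-1-olate | CCCCC/C=C\C[C@@]1(O[Si](CC)(CC)CC)C=C(O[Li])C1 | intermediate
9 | (3S)-3-[(2Z)-oct-2-en-1-yl]-1,3-bis(triethylsilyloxy)cyclobut-1-ene | CCCCC/C=C\C[C@@]1(O[Si](CC)(CC)CC)C=C(O[Si](CC)(CC)CC)C1 | intermediate
10 | (3S)-5,5-dibromo-3-[(2Z)-oct-2-en-1-yl]-1,3-bis(triethylsilyloxy)bicyclo[2.1.0]pentane (both faces of ring fusion) | CCCCC/C=C\C[C@@]1(O[Si](CC)(CC)CC)C2C(Br)(Br)C2(O[Si](CC)(CC)CC)C1 | intermediate
11 | (4S)-2-bromo-4-[(2Z)-oct-2-en-1-yl]-1,4-bis(triethylsilyloxy)cyclopent-2-en-1-ylium bromide | CCCCC/C=C\C[C@@]1(O[Si](CC)(CC)CC)C=C(Br)C(=[O+][Si](CC)(CC)CC)C1.[Br-] | intermediate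
12 | (4S)-2-bromo-4-[(2Z)-oct-2-en-1-yl]-4-(triethylsilyloxy)cyclopent-2-en-1-one | CCCCC/C=C\C[C@@]1(O[Si](CC)(CC)CC)C=C(Br)C(=O)C1 | intermediate
13 | methyl hex-5-enoate | COC(=O)CCCC=C | starting material
14 | (2E)-but-2-enal | C/C=C/C=O | starting material
15 | methyl (5E)-7-oxohept-5-enoate | COC(=O)CCC/C=C/C=O | intermediate
16 | lithium (3S)-5-bromo-3-[(2Z)-oct-2-en-1-yl]-3-(triethylsilyloxy)cyclopenta-1,4-dien-1-olate | CCCCC/C=C\C[C@@]1(O[Si](CC)(CC)CC)C=C(Br)C(O[Li])=C1 | intermediate
17 | methyl (5E)-7-{(2S)-4-bromo-2-[(2Z)-oct-2-en-1-yl]-5-oxo-2-(triethylsilyloxy)cyclopent-3-en-1-yl}-7-hydroxyhept-5-enoate (diastereomer mixture at C7 and C8) | CCCCC/C=C\C[C@@]1(O[Si](CC)(CC)CC)C=C(Br)C(=O)C1C(O)/C=C/CCCC(=O)OC | intermediate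
18 | methyl (5E)-7-{(2S)-4-bromo-2-[(2Z)-oct-2-en-1-yl]-5-oxo-2-(triethylsilyloxy)cyclopent-3-en-1-yl}-7-(methanesulfonyloxy)hept-5-enoate | CCCCC/C=C\C[C@@]1(O[Si](CC)(CC)CC)C=C(Br)C(=O)C1C(OS(C)(=O)=O)/C=C/CCCC(=O)OC | intermediate
19 | methyl (5E,7E)-7-{(2R)-4-bromo-2-[(2Z)-oct-2-en-1-yl]-5-oxo-2-(triethylsilyloxy)cyclopent-3-en-1-ylidene}hept-5-enoate | CCCCC/C=C\C[C@@]1(O[Si](CC)(CC)CC)C=C(Br)C(=O)/C1=C/C=C/CCCC(=O)OC | intermediate
20 | methyl (5E,7E)-7-{(2R)-4-bromo-2-hydroxy-2-[(2Z)-oct-2-en-1-yl]-5-oxocyclopent-3-en-1-ylidene}hept-5-enoate | CCCCC/C=C\C[C@@]1(O)C=C(Br)C(=O)/C1=C/C=C/CCCC(=O)OC | target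

Total step count: 10. Longest linear sequence: 9 (steps 1–6, 8, 9, 10).

Steps most likely to fail

Step 5. The amide may not tell the two enantiotopic CH2 groups apart well enough, because the two C3 substituents differ little in size, and a low enantiomeric excess cannot be corrected later. The fallback is an enzymatic resolution with recycling. It sets out from 7, which with isopropenyl acetate and catalytic TsOH gives the racemic enol acetate rac-3-[(2Z)-oct-2-en-1-yl]-3-(triethylsilyloxy)cyclobut-1-en-1-yl acetate F1. A lipase (one from a commercial panel that spares the required enantiomer; butan-1-ol, tert-butyl methyl ether) transesterifies the unwanted enantiomer back to achiral 7, which is recycled, and leaves the (3S)-enol acetate F2. F2 is cleaved with MeLi (2 equiv, THF, −78 °C) to the lithium enolate 8, where the route is rejoined before silylation to 9.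

Step 6. tert-Butoxide may strip the enol silyl group before carbene transfer, which returns achiral 7. Excess carbene may also add to the C14=C15 alkene, or the bromoenone may degrade in the basic medium. The fallback separates ring enlargement from bromination and avoids the carbene base; it sets out from 9 and comes back at 12.
- Furukawa cyclopropanation (Et2Zn, CH2I2, CH2Cl2, 0 °C) gives the silyloxybicyclopentane F3.
- FeCl3 in DMF opens its central bond to the ring-enlarged β-chloro ketone F4.
- NaOAc in MeOH eliminates HCl to the enone F5.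
- H2O2/NaOH in MeOH epoxidises only the enone double bond to the epoxy ketone F6.
- LiBr with AcOH in THF opens it at the α-carbon to the bromohydrin F7.
- MsCl/Et3N converts F7 through its mesylate F8 into 12.

Step 2. The allylbarium may partly add through its γ-carbon, lose its Z geometry if it warms, or enolise the ketone. The fallback builds the chain in two stages: it sets out from 3, which with allylmagnesium bromide (THF, −78 °C) gives 3,3-dimethoxy-1-(prop-2-en-1-yl)cyclobutan-1-ol F9. Z-selective cross-metathesis of F9 with hept-1-ene (cyclometalated Z-selective ruthenium catalyst of the Grubbs type, THF, 35 °C) returns to the route at 5.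

Further compounds

F1 | step 5 | rac-3-[(2Z)-oct-2-en-1-yl]-3-(triethylsilyloxy)cyclobut-1-en-1-yl acetate | CCCCC/C=C\CC1(O[Si](CC)(CC)CC)C=C(OC(C)=O)C1
F2 | step 5 | (3S)-3-[(2Z)-oct-2-en-1-yl]-3-(triethylsilyloxy)cyclobut-1-en-1-yl acetate | CCCCC/C=C\C[C@@]1(O[Si](CC)(CC)CC)C=C(OC(C)=O)C1
F3 | step 6 | (3S)-3-[(2Z)-oct-2-en-1-yl]-1,3-bis(triethylsilyloxy)bicyclo[2.1.0]pentane | CCCCC/C=C\C[C@@]1(O[Si](CC)(CC)CC)C2CC2(O[Si](CC)(CC)CC)C1
F4 | step 6 | (4S)-3-chloro-4-[(2Z)-oct-2-en-1-yl]-4-(triethylsilyloxy)cyclopentan-1-one | CCCCC/C=C\C[C@@]1(O[Si](CC)(CC)CC)C(Cl)CC(=O)C1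
F5 | step 6 | (4S)-4-[(2Z)-oct-2-en-1-yl]-4-(triethylsilyloxy)cyclopent-2-en-1-one | CCCCC/C=C\C[C@@]1(O[Si](CC)(CC)CC)C=CC(=O)C1
F6 | step 6 | (4S)-4-[(2Z)-oct-2-en-1-yl]-4-(triethylsilyloxy)-6-oxabicyclo[3.1.0]hexan-2-one | CCCCC/C=C\C[C@@]1(O[Si](CC)(CC)CC)C2OC2C(=O)C1
F7 | step 6 | (4S)-2-bromo-3-hydroxy-4-[(2Z)-oct-2-en-1-yl]-4-(triethylsilyloxy)cyclopentan-1-one | CCCCC/C=C\C[C@@]1(O[Si](CC)(CC)CC)C(O)C(Br)C(=O)C1
F8 | step 6 | (4S)-2-bromo-3-(methanesulfonyloxy)-4-[(2Z)-oct-2-en-1-yl]-4-(triethylsilyloxy)cyclopentan-1-one | CCCCC/C=C\C[C@@]1(O[Si](CC)(CC)CC)C(OS(C)(=O)=O)C(Br)C(=O)C1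
F9 | step 2 | 3,3-dimethoxy-1-(prop-2-en-1-yl)cyclobutan-1-ol | C=CCC1(O)CC(OC)(OC)C1
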